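**Retrosynthetic overview**

1. Target ⇒ two molecules of chloranthalactone A by head-to-head [2+2] photodimerisation across C8=C9; the cyclobutane is formed last.
2. Chloranthalactone A ⇒ a seco-lactone with a 2-substituted acrolein on C5 and a vinyl group on C10; an intramolecular vinylcarbene [2+1] builds the cyclopropane and ring B together, with the exocyclic methylene already in place (key step).
3. Seco-lactone ⇒ trans-4-isopropenyl-3-methyl-3-vinylcyclohexanone by pyruvate aldol and dehydrative enol-lactonisation (butenolide), then allylic oxidation of the isopropenyl CH3.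
4. That ketone ⇒ (1R,5R)-(+)-verbenone by vinyl conjugate addition anti to the gem-dimethyl bridge, then cyclobutane fragmentation; C5 and C10 come from the chiral pool.
5. Ring order: ring C (the verbenone six-membered ring) → butenolide → cyclopropane + ring B → cyclobutane.

Assumption: (1R,5R)-(+)-verbenone of high enantiomeric purity is taken as commercial (it is also made in two steps from (+)-α-pinene); positions are given in lindenane numbering (C1–C15), also for the seco intermediates.

**Route**

Step 1
Reactants: 1 (1R,5R)-(+)-verbenone; 2 vinylmagnesium bromide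
Product: 3 (1R,4S,5S)-4-ethenyl-4,6,6-trimethylbicyclo[3.1.1]heptan-2-one
Conditions: CH2=CHMgBr (1.5 equiv), CuBr·SMe2 (10 mol %), THF, −40 → 0 °C; then 1 M HCl
Reagents that add atoms: vinylmagnesium bromide (2), C=C[Mg]Br
Why: Copper-catalysed conjugate (1,4-) addition of the Grignard reagent to the enone, in which the vinyl group enters C4 from the face anti to the gem-dimethyl bridge, so that the quaternary centre (later C10) is set by the bicyclic framework with its methyl syn to the bridge.

Step 2
Reactants: 3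
Product: 6 (3S,4S)-3-ethenyl-3-methyl-4-(prop-1-en-2-yl)cyclohexan-1-one, via tertiary iodide silyl enol ether 4 (not isolated), via isopropenyl silyl enol ether 5 (not isolated)
Conditions: Me3SiI (1.3 equiv), CH2Cl2, −40 → 0 °C; DBU (2.5 equiv), 0 °C → rt; then 1 M HCl, THF
Reagents that add atoms: none
Why: Ketone-assisted heterolytic fragmentation of the strained cyclobutyl ketone (retro-Prins-type ring opening by Me3SiI) cleaves the C1–C6 bond to a silyl enol ether and a tertiary iodide, E2 elimination with DBU gives the isopropenyl group (the tetrasubstituted alkene is disfavoured by allylic 1,3-strain against the neighbouring quaternary carbon) and acid work-up frees the ketone, while neither stereocentre is touched, so C5 and C10 carry isopropenyl and vinyl trans.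

Step 3
Reactants: 6; 7 ethyl pyruvate
Product: 8 ethyl 2-[(4S,5S)-4-ethenyl-4-methyl-2-oxo-5-(prop-1-en-2-yl)cyclohexyl]-2-hydroxypropanoate (mixture of epimers at the two new centres)
Conditions: LiN(iPr)2 (1.1 equiv), THF, −78 °C; ethyl pyruvate (1.3 equiv), −78 °C; AcOH quench
Reagents that add atoms: ethyl pyruvate (7), CCOC(=O)C(C)=O
Why: Kinetic deprotonation takes place at C7 (the CH2 remote from the quaternary C10) and the lithium enolate undergoes aldol addition to the ketone carbonyl of ethyl pyruvate; both new stereocentres are removed in step 4, so their mixture does not matter.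

Step 4
Reactants: 8
Product: 9 (5S,6S)-6-ethenyl-3,6-dimethyl-5-(prop-1-en-2-yl)-5,6-dihydro-1-benzofuran-2(4H)-one
Conditions: p-TsOH·H2O (10 mol %), benzene, reflux, Dean–Stark
Reagents that add atoms: none
Why: Acid-catalysed dehydration of the tertiary aldol (C7=C11) and enol-lactonisation of the C8 enol onto the ester give the γ-alkylidene butenolide with the C8=C9 bond; no stereocentre is formed and C5 and C10 cannot epimerise.

Step 5
Reactants: 9
Product: 11 2-[(5R,6S)-6-ethenyl-3,6-dimethyl-2-oxo-2,4,5,6-tetrahydro-1-benzofuran-5-yl]prop-2-enal, via allylic alcohol 10 (not isolated)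
Conditions: SeO2 (0.3 equiv), t-BuOOH (3 equiv), CH2Cl2, 0 °C → rt; then Dess–Martin periodinane (1.3 equiv), rt
Reagents that add atoms: selenium dioxide, O=[Se]=O; tert-butyl hydroperoxide, CC(C)(C)OO
Why: SeO2/t-BuOOH allylic oxidation (ene reaction then [2,3]-sigmatropic shift) attacks the most electron-rich alkene, the isopropenyl group, at its CH3 rather than at the tertiary C5–H, and Dess–Martin oxidation converges the alcohol/aldehyde mixture to the enal; no stereocentre changes (the C5 descriptor changes only through CIP priorities).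

Step 6
Reactants: 11; 12 2,4,6-tri(propan-2-yl)benzenesulfonohydrazide
Product: 15 chloranthalactone A [linden-4(15),7(11),8-trien-12,8-olide; 1α-H, 3α-H, 5α-H, 10β-CH3], via sulfonylhydrazone 13 (not isolated), via vinyldiazomethane 14 (not isolated)
Conditions: 12 (1.05 equiv), 4 Å MS, toluene, rt; then Cs2CO3 (2 equiv), Co(TPP) (cobalt tetraphenylporphyrin, C44H28CoN4; 5 mol %), toluene, 40 °C
Reagents that add atoms: none
Why: Proposed new method: the hydrazone gives the vinyldiazomethane in situ and Co(TPP) (divalent cobalt) turns it into a cobalt-carbene radical at C3, which adds to the terminal carbon C2 of the C10 vinyl group through a chair-like six-membered transition state (C14 methyl axial, C3–Co bond equatorial), after which the C1 radical closes the C1–C3 bond by 3-exo attack with release of the cobalt porphyrin, so that the cyclopropane and ring B form together with the exocyclic methylene in place; C2 is the out-of-plane apex of that chair on the methyl-bearing face, which puts the cyclopropane CH2 syn to C14 with H1 and H3 anti, as in the target, whereas a concerted Rh or Cu carbenoid addition would be expected to prefer the other cyclopropane face through a boat-like bicyclo[3.1.0]hexane transition state; closest known reaction type: metalloradical intramolecular cyclopropanation with cobalt porphyrins and diazo compounds generated in situ from sulfonylhydrazones.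

Step 7
Reactants: 15 chloranthalactone A (two molecules)
Product: 16 the target, the C2-symmetric head-to-head cyclobutane dimer of 15 (new bonds C8–C8′ and C9–C9′)
Conditions: hν (high-pressure Hg lamp, Pyrex filter), hexane, rt
Reagents that add atoms: none
Why: [2+2] photocycloaddition of the C8=C9 enol-lactone double bonds, head to head, each monomer reacting on its α face (anti to the C14 methyl on the neighbouring C10) and the two halves anti across the four-membered ring, which gives the cis-anti-cis cyclobutane with C8, C9, C8′ and C9′ as in the target.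

**Compound list**

1 | (1R,5R)-(+)-verbenone, (1R,5R)-4,6,6-trimethylbicyclo[3.1.1]hept-3-en-2-one | CC1=CC(=O)[C@@H]2C[C@H]1C2(C)C | starting material
2 | vinylmagnesium bromide | C=C[Mg]Br | starting material
3 | (1R,4S,5S)-4-ethenyl-4,6,6-trimethylbicyclo[3.1.1]heptan-2-one (vinyl anti to the gem-dimethyl bridge) | C=C[C@]1(C)CC(=O)[C@@H]2C[C@H]1C2(C)C | intermediate
4 | trimethyl{[(4R,5S)-5-ethenyl-4-(2-iodopropan-2-yl)-5-methylcyclohex-1-en-1-yl]oxy}silane | CC(C)(I)[C@@H]1CC=C(O[Si](C)(C)C)C[C@@]1(C)C=C | intermediate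
5 | trimethyl{[(4S,5S)-5-ethenyl-5-methyl-4-(prop-1-en-2-yl)cyclohex-1-en-1-yl]oxy}silane | C=C(C)[C@@H]1CC=C(O[Si](C)(C)C)C[C@@]1(C)C=C | intermediate
6 | (3S,4S)-3-ethenyl-3-methyl-4-(prop-1-en-2-yl)cyclohexan-1-one (vinyl and isopropenyl trans) | C=C(C)[C@@H]1CCC(=O)C[C@@]1(C)C=C | intermediate
7 | ethyl pyruvate | CCOC(=O)C(C)=O | starting material
8 | ethyl 2-[(4S,5S)-4-ethenyl-4-methyl-2-oxo-5-(prop-1-en-2-yl)cyclohexyl]-2-hydroxypropanoate (epimer mixture at ring C1 and at the carbinol carbon) | C=C(C)[C@@H]1CC(C(C)(O)C(=O)OCC)C(=O)C[C@@]1(C)C=C | intermediate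
9 | (5S,6S)-6-ethenyl-3,6-dimethyl-5-(prop-1-en-2-yl)-5,6-dihydro-1-benzofuran-2(4H)-one | C=C(C)[C@@H]1CC2=C(C)C(=O)OC2=C[C@@]1(C)C=C | intermediate
10 | (5R,6S)-6-ethenyl-5-(3-hydroxyprop-1-en-2-yl)-3,6-dimethyl-5,6-dihydro-1-benzofuran-2(4H)-one | C=C(CO)[C@@H]1CC2=C(C)C(=O)OC2=C[C@@]1(C)C=C | intermediate
11 | 2-[(5R,6S)-6-ethenyl-3,6-dimethyl-2-oxo-2,4,5,6-tetrahydro-1-benzofuran-5-yl]prop-2-enal | C=C(C=O)[C@@H]1CC2=C(C)C(=O)OC2=C[C@@]1(C)C=C | intermediate
12 | 2,4,6-tri(propan-2-yl)benzenesulfonohydrazide | CC(C)c1cc(C(C)C)c(S(=O)(=O)NN)c(C(C)C)c1 | starting material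
13 | N′-{(E)-2-[(5R,6S)-6-ethenyl-3,6-dimethyl-2-oxo-2,4,5,6-tetrahydro-1-benzofuran-5-yl]prop-2-en-1-ylidene}-2,4,6-tri(propan-2-yl)benzenesulfonohydrazide | C=C(/C=N/NS(=O)(=O)c1c(C(C)C)cc(C(C)C)cc1C(C)C)[C@@H]1CC2=C(C)C(=O)OC2=C[C@@]1(C)C=C | intermediate
14 | (5R,6S)-5-(3-diazoprop-1-en-2-yl)-6-ethenyl-3,6-dimethyl-5,6-dihydro-1-benzofuran-2(4H)-one | C=C(C=[N+]=[N-])[C@@H]1CC2=C(C)C(=O)OC2=C[C@@]1(C)C=C | intermediate
15 | chloranthalactone A, linden-4(15),7(11),8-trien-12,8-olide (1α-H, 3α-H, 5α-H, 10β-CH3) | C=C1[C@H]2C[C@H]2[C@@]2(C)[C@H]1CC1=C(C)C(=O)OC1=C2 | intermediate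
16 | CNP0265879.1, head-to-head cis-anti-cis cyclobutane dimer of 15 (C8–C8′ and C9–C9′ bonds on the α faces, lactone oxygens on C8 and C8′) | C=C1[C@H]2C[C@H]2[C@@]2(C)[C@H]1CC1=C(C)C(=O)O[C@]13[C@H]2[C@H]1[C@@]2(C)[C@@H]4C[C@@H]4C(=C)[C@@H]2CC2=C(C)C(=O)O[C@@]213 | target

**Step count**

Total steps: 7. Longest linear sequence: 7 (1 → 16).

**Steps most likely to fail, each with a fallback**

Step 6 (key step). Three things can go wrong: the vinyldiazomethane may close to a pyrazole before the catalyst captures it; the allyl-type carbene radical may react through its other terminus (C15) to give a formal [3+2] product; and the cyclopropane may form on the face anti to C14. The face selectivity is the weakest point, because it rests on the stepwise chair argument and not on a stereocentre.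

The fallback sets out from 6 and comes back at 15. It fixes the cyclopropane face with an sp3 stereocentre at C4:
- Ethylene glycol and PPTS (benzene, reflux) convert 6 into the ketal (7S,8S)-7-ethenyl-7-methyl-8-(prop-1-en-2-yl)-1,4-dioxaspiro[4.5]decane F1.
- O3 at −78 °C (CH2Cl2/MeOH, indicator dye, then Me2S) cleaves only the 1,1-disubstituted alkene to the methyl ketone 1-[(7S,8R)-7-ethenyl-7-methyl-1,4-dioxaspiro[4.5]decan-8-yl]ethan-1-one F2.
- Dimethylsulfonium methylide (Me3S+ I−, n-BuLi, THF) adds under Felkin–Anh control, with C10 as the large group, to give the epoxide (7S,8R)-7-ethenyl-7-methyl-8-[(2S)-2-methyloxiran-2-yl]-1,4-dioxaspiro[4.5]decane F3.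
- LiTMP (lithium 2,2,6,6-tetramethylpiperidide; t-BuOMe, 0 °C → rt) lithiates the epoxide CH2, and the lithium carbenoid cyclopropanates the vinyl group with the C4–O bond trans to the new cyclopropane. This gives the tertiary alcohol 4α-hydroxy-11,12,13-trinorlindenan-8-one ethylene ketal F4, with the cyclopropane CH2 syn to C14.
- SOCl2/pyridine (−20 °C) eliminates anti through the methyl hydrogens (H5 is syn to the hydroxyl) to 11,12,13-trinorlinden-4(15)-en-8-one ethylene ketal F5.
- PPTS in wet acetone frees 11,12,13-trinorlinden-4(15)-en-8-one F6.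
- LiN(iPr)2 then ethyl pyruvate gives the aldol ethyl 2-hydroxy-2-(8-oxo-11,12,13-trinorlinden-4(15)-en-7-yl)propanoate F7, and p-TsOH in refluxing benzene closes the butenolide to 15.

Step 5. The alkylidene butenolide may not tolerate SeO2/t-BuOOH, and oxidation at C6 or C13 or over-oxidation can compete. The fallback sets out from 9 and comes back at 11. Ene-type chlorination with Ca(OCl)2 and CO2 (CH2Cl2/H2O, 0 °C) gives the allylic chloride (5R,6S)-5-(3-chloroprop-1-en-2-yl)-6-ethenyl-3,6-dimethyl-5,6-dihydro-1-benzofuran-2(4H)-one F8. N-Methylmorpholine N-oxide (MeCN, rt, Kornblum-type oxidation) then converts the CH2Cl group into the aldehyde of 11.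

Step 2. The tertiary cation may be trapped by the neighbouring vinyl group, HI may add to an alkene, or elimination may give some isopropylidene isomer. The fallback sets out from 3 and comes back at 6. BF3·OEt2, Zn(OAc)2 and Ac2O (rt) open the cyclobutane with acetate capture to (4R,5S)-4-(2-acetoxypropan-2-yl)-5-ethenyl-5-methylcyclohex-1-en-1-yl acetate F9. K2CO3 in MeOH gives (3S,4R)-3-ethenyl-4-(2-hydroxypropan-2-yl)-3-methylcyclohexan-1-one F10, and Burgess reagent (benzene, 50 °C) dehydrates it to 6.

Further compounds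
F1 | step 6 | (7S,8S)-7-ethenyl-7-methyl-8-(prop-1-en-2-yl)-1,4-dioxaspiro[4.5]decane | C=C(C)[C@@H]1CCC2(OCCO2)C[C@@]1(C)C=C
F2 | step 6 | 1-[(7S,8R)-7-ethenyl-7-methyl-1,4-dioxaspiro[4.5]decan-8-yl]ethan-1-one | CC(=O)[C@@H]1CCC2(OCCO2)C[C@@]1(C)C=C
F3 | step 6 | (7S,8R)-7-ethenyl-7-methyl-8-[(2S)-2-methyloxiran-2-yl]-1,4-dioxaspiro[4.5]decane | C[C@@]1(CO1)[C@@H]2CCC3(OCCO3)C[C@@]2(C)C=C
F4 | step 6 | 4α-hydroxy-11,12,13-trinorlindenan-8-one ethylene ketal (4β-CH3, cyclopropane CH2 β) | C[C@@]1(O)[C@H]2C[C@H]2[C@@]2(C)[C@H]1CCC1(OCCO1)C2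
F5 | step 6 | 11,12,13-trinorlinden-4(15)-en-8-one ethylene ketal | C=C1[C@H]2C[C@H]2[C@@]2(C)[C@H]1CCC1(OCCO1)C2
F6 | step 6 | 11,12,13-trinorlinden-4(15)-en-8-one | C=C1[C@H]2C[C@H]2[C@@]2(C)[C@H]1CCC(=O)C2
F7 | step 6 | ethyl 2-hydroxy-2-(8-oxo-11,12,13-trinorlinden-4(15)-en-7-yl)propanoate (epimer mixture at C7 and the carbinol carbon) | C=C1[C@H]2C[C@H]2[C@@]2(C)[C@H]1CC(C(C)(O)C(=O)OCC)C(=O)C2
F8 | step 5 | (5R,6S)-5-(3-chloroprop-1-en-2-yl)-6-ethenyl-3,6-dimethyl-5,6-dihydro-1-benzofuran-2(4H)-one | C=C(CCl)[C@@H]1CC2=C(C)C(=O)OC2=C[C@@]1(C)C=C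
F9 | step 2 | (4R,5S)-4-(2-acetoxypropan-2-yl)-5-ethenyl-5-methylcyclohex-1-en-1-yl acetate | CC(C)(OC(C)=O)[C@@H]1CC=C(OC(C)=O)C[C@@]1(C)C=C
F10 | step 2 | (3S,4R)-3-ethenyl-4-(2-hydroxypropan-2-yl)-3-methylcyclohexan-1-one | CC(C)(O)[C@@H]1CCC(=O)C[C@@]1(C)C=C
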